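## The problem

Target 16 is a 3,3a,4,5-tetrahydrobenzofuran-6(2H)-one. Ring A (O1, C2, C3, C3a, C7a) is a dihydrofuran and ring B (C3a, C4, C5, C6, C7, C7a) a cyclohexenone. The rings share the C3a–C7a bond: C3a is an all-carbon quaternary centre bearing the allyl group, and C7a is the enol-ether carbon of a vinylogous ester O1–C7a=C7(OMe)–C6=O.

Four stereocentres must be set: C2 (methyl, R), C3 (3,4,5-trimethoxyphenyl, S), C3a (allyl, R) and C5 (methoxy, S). Methyl and aryl are trans, aryl and allyl are trans, and the C5 methoxy group is cis to the allyl group. C2 can be bought and can direct C3 by 1,2-induction, and the C3 aryl group can direct the electrophile that completes C3a. C5 is α to the ketone, epimerisable and remote from C2 and C3, so only the angular allyl group can control it, and it must be set last under kinetic conditions.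

Several groups limit the choice of reagents. The terminal alkene rules out catalytic hydrogenation, the α-methoxy ketone is sensitive to base, the vinylogous ester to aqueous acid, and the arene is electron-rich. On any cyclohexadienone intermediate the C3a allyl group can migrate under strong acid or heat (dienone–phenol or Cope pathways).

The feature that opens the structure is that C5(OMe)–C6(=O)–C7(OMe) is, atom for atom, 1,3-dimethoxyacetone 11. C7a with O1 is a γ-lactone carbonyl with its ring oxygen, and C4 can be carried as an aldehyde on C3a. Ring B is therefore a [3+3] union of a ketone used at both α-carbons with the 1,3-dielectrophile formyl lactone 10.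

## Retrosynthesis

**16 ⇒ 15.** No skeletal bond is cut; the C4–H and C5–H bonds are removed to give the cross-conjugated dienone 15. This puts C4 at the aldehyde oxidation level that the annulation needs and removes the only epimerisable stereocentre from all earlier steps. Carrying a C4 hydroxyl forward instead would leave two uncontrolled centres and a separate deoxygenation. The forward step must deliver hydride to C4 only, spare the terminal alkene, and protonate C5 on the face opposite the angular allyl group.

**15 ⇒ 10 + 11.** The C4–C5 and C7–C7a bonds are cut, and the O1–C7a bond is traced back to the lactone C–O bond of 10. Cutting ring A instead (O1–C2, C2–C3) would leave the quaternary C3a to be made by dearomatising ring B. Cutting at C6 would call for a carbonyl dianion equivalent. The chosen cut removes ring B completely, leaves a monocyclic lactone holding all three ring A stereocentres, and uses a symmetric, achiral ketone whose two α-carbons are interchangeable. The forward reaction must attack the aldehyde before the lactone, enolise the distal methoxymethyl group, acylate at the hindered lactone carbonyl, and then re-close O1–C7a and dehydrate without moving the allyl group.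

**10 ⇒ 9.** The C3a–allyl bond is cut. The allyl group has to arrive after the formyl carbon, because the last electrophile enters anti to the C3 aryl group. The reverse order would give the C3a epimer. The precursor 9 is a stabilised formyl-lactone enol with no quaternary centre. The forward step needs C- over O-allylation and high facial selectivity, which a palladium-catalysed allylation of the soft enolate should provide.

**9 ⇒ 8.** The C3a–C4 bond is cut (formyl removed). A crossed Claisen formylation is the shortest way to put an aldehyde-level carbon on a lactone α-carbon and activates that carbon for the next alkylation. Lactone 8 has only the two contiguous centres C2 and C3.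

**8 ⇒ 4 + 5.** The C3–aryl bond is cut. Conjugate addition of the aryl Grignard reagent 6, made from bromide 5, to butenolide 4 uses the C2 methyl group to set C3 trans. A cut at C2–C3 would need an aldol-type union with two new centres and no resident control. The butenolide carries one stereocentre and five carbons.

**4 ⇒ 2 ⇒ 1.** The lactone C–O bond is opened to the Z-hydroxy acid 3, the alkene is traced to the alkyne of 2, and the C3a–C7a bond is cut by decarboxylation to alkynol 1. The C2 stereocentre is bought in 1, and two operations (carboxylation, semihydrogenation with lactonisation) reach 4 without protecting groups.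

## Roads not taken

**Alternative 1:** Ring A is cut at O1–C2 and C2–C3 on an aromatic ring B. A base unmasks the ortho-quinone methide A1. A cinchona-derived ammonium ylide of a bromoacetate ester adds at C3, and the phenoxide oxygen displaces the ammonium group at C2, giving the trans dihydrobenzofuran ester A2. After reduction of the ester to the C2 methyl group and removal of the benzyl ether, allylation at C3a, para to the freed phenolic oxygen, would dearomatise ring B. This reaches the same dienone 15 and the same final reduction.
- Merits: convergent, both enantiomers available from the choice of alkaloid, and stable aromatic intermediates in which all ring B oxygens are in place early.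
- Weak points: the pentasubstituted quinone methide precursor takes several steps; the C2 methyl arrives as an ester and costs about three further steps; the enantioselectivity of the [4+1] step with so electron-rich a partner is uncertain; the dearomative allylation must beat O-allylation and revert-prone Claisen equilibria.
- Comparison: this road is better in freedom of absolute configuration and in not needing a strong-base cascade. The chosen plan answers with about half the step count, a methyl group that is correct from the start, and a quaternary centre made by enolate allylation under 1,2-induction.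

**Alternative 2:** The C3–aryl and C3a–allyl bonds are cut in one operation on butenolide A3, which already carries C4–C5–C6 as a 2-methoxypropanoate arm. The aryl cuprate derived from 6 adds anti to the methyl group, and the enolate is trapped by an allyl halide anti to the aryl group, giving A4. No ring closes.
- Merits: two stereocentres including the quaternary one in one flask, and C4 arrives as CH2, so no dienone and no final conjugate reduction are needed. In oxidation-state economy this road is better.
- Weak points: A3 must be made separately. Cuprate addition to an α-substituted butenolide and alkylation of the resulting fully substituted enolate are both sluggish. Ring B still lacks C7, so a methoxymethyl carbanion equivalent must be added to the ester in the presence of the lactone, and the same Claisen closure C7–C7a must follow. That closure exposes the early C5 centre to base, so its configuration has to be set again at the end anyway.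
- Comparison: the chosen plan pays with one extra reduction and a sensitive dienone, but takes C5–C6–C7 from one purchased ketone and forms the quaternary centre from a soft, well-behaved enolate.

**Alternative 3:** Ring A is built as a lactone by cutting C2–C3 and the lactone C–O bond. The allylchromium species formed from bromide A5 with CrCl2 adds through its aryl-bearing carbon to acetaldehyde A6, anti, and the alkoxide lactonises to the trans α-methylene lactone A7. The exocyclic methylene is C4 at the CH2 level. A Michael addition of enolate 12 followed by Claisen closure would then be the classical Michael–Claisen [3+3] route to ring B.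
- Merits: a very short approach to the lactone, and no dienone or end-game reduction. In step economy up to the lactone and in oxidation level at C4 this road is as good or better.
- Weak points: the key step is racemic unless a chiral ligand is added, and enantiofacial discrimination of so small an aldehyde is poor. After the Michael addition, the lactone α-carbon must still be allylated to the quaternary C3a in the presence of a more acidic ketone, so regioselective enolisation is a real obstacle.
- Comparison: the chosen plan offers secure absolute configuration from 1 and installs the allyl group before any ketone is present.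

Key step: step 6

Remarks on the chemistry:
- Atom labels follow the benzofuran numbering of 16 throughout.
- Compounds 1, 5 and 11 are taken as purchased.
- Enol 9 and enolate 12 are drawn as single geometric isomers.
- Compounds 13 and 14 are mixtures at the carbinol and methoxy-bearing carbons, and 14 is also an enol/keto mixture. All of this is erased when 15 forms.

## Route

Step 1
Reactants: 1 (R)-but-3-yn-2-ol
Product: 2 (R)-4-hydroxypent-2-ynoic acid
Conditions: n-BuLi (2.1 equiv), THF, −78 → −30 °C; CO2 (g), −78 → 0 °C; 2 M HCl
Reagents that add atoms: carbon dioxide, O=C=O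
Why: Two equivalents of n-BuLi give the lithium alkoxide–acetylide, and the acetylide carbon is carboxylated by CO2 (carboxylation of a metal acetylide); the carbinol stereocentre (future C2) takes no part.

Step 2
Reactants: 2 (R)-4-hydroxypent-2-ynoic acid
Product: 4 (R)-5-methylfuran-2(5H)-one, via hydroxy enoic acid 3 (not isolated)
Conditions: H2 (1 atm), Pd/CaCO3 poisoned with Pb(OAc)2, quinoline, EtOAc, 20 °C; filter; TsOH·H2O (cat.), CH2Cl2, 20 °C
Reagents that add atoms: none
Why: Lindlar semihydrogenation should give the Z-alkene 3, in which hydroxyl and carboxyl are cis, so acid-catalysed lactonisation to the butenolide is fast; the conditions are too weakly basic to enolise the γ-position, so the future C2 centre is kept.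

Step 3
Reactants: 4 (R)-5-methylfuran-2(5H)-one; 5 5-bromo-1,2,3-trimethoxybenzene
Product: 8 (4R,5R)-5-methyl-4-(3,4,5-trimethoxyphenyl)dihydrofuran-2(3H)-one, via aryl Grignard reagent 6 (not isolated), via silyl ketene acetal 7 (not isolated)
Conditions: 5, Mg, THF, 50 °C; then CuBr·SMe2 (10 mol %), Me3SiCl (2 equiv), 4, THF, −78 → −40 °C; 1 M HCl
Reagents that add atoms: none
Why: Copper-catalysed, Me3SiCl-accelerated 1,4-addition of Grignard reagent 6 to the butenolide; the aryl group should enter anti to the γ-methyl group (steric approach control, general for 5-substituted 2(5H)-furanones), which sets C3 trans to C2, and ketene acetal 7 is hydrolysed on acidic work-up.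

Step 4
Reactants: 8 (4R,5R)-5-methyl-4-(3,4,5-trimethoxyphenyl)dihydrofuran-2(3H)-one
Product: 9 (4S,5R)-3-(hydroxymethylidene)-5-methyl-4-(3,4,5-trimethoxyphenyl)dihydrofuran-2(3H)-one
Conditions: NaH (2 equiv), HCO2Et (5 equiv), EtOH (cat.), THF, 0 → 20 °C; 1 M HCl
Reagents that add atoms: ethyl formate, CCOC=O
Why: Crossed Claisen condensation of the lactone enolate with a non-enolisable formate, driven by formation of the stabilised sodium enolate; C3 is not acidic under these conditions and C3a stays trigonal, so no stereocentre is set or lost.

Step 5
Reactants: 9 (4S,5R)-3-(hydroxymethylidene)-5-methyl-4-(3,4,5-trimethoxyphenyl)dihydrofuran-2(3H)-one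
Product: 10 (3S,4S,5R)-3-allyl-5-methyl-2-oxo-4-(3,4,5-trimethoxyphenyl)tetrahydrofuran-3-carbaldehyde
Conditions: NaH (1.0 equiv), THF, 0 °C; allyl acetate (1.2 equiv), Pd(PPh3)4 (5 mol %), THF, 20 °C
Reagents that add atoms: allyl acetate, C=CCOC(C)=O
Why: Tsuji–Trost allylation: zerovalent palladium ionises allyl acetate and the stabilised formyl-lactone enolate attacks through carbon, any O-allyl enol ether being re-ionised and funnelled to the C-allyl product; the electrophile should approach the planar enolate anti to the vicinal C3 aryl group, which sets the quaternary C3a with allyl trans to aryl and the formyl group cis to it.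

Step 6
Reactants: 10 (3S,4S,5R)-3-allyl-5-methyl-2-oxo-4-(3,4,5-trimethoxyphenyl)tetrahydrofuran-3-carbaldehyde; 11 1,3-dimethoxyacetone
Product: 15 (2R,3S,3aS)-3a-allyl-5,7-dimethoxy-2-methyl-3-(3,4,5-trimethoxyphenyl)-3,3a-dihydrobenzofuran-6(2H)-one, via lithium enolate 12 (not isolated), via aldol adduct 13 (not isolated), via hydroxy dione 14 (not isolated)
Conditions: 11, LiN(i-Pr)2 (1.1 equiv), THF, −78 °C; 10, −78 °C; LiN(i-Pr)2 (1.3 equiv), −78 → 0 °C; 2 M HCl; then TsOH·H2O (10 mol %), 4 Å MS, PhMe, 40 °C
Reagents that add atoms: none
Why: Enolate 12 adds to the non-enolisable aldehyde of 10 to form C4–C5 (aldolate of 13); the second portion of amide base removes a proton from the distal methoxymethyl carbon C7, and that enolate attacks the lactone carbonyl to form C7–C7a in a 6-exo-trig Claisen (Dieckmann-type) closure of ring B. Collapse of the tetrahedral intermediate expels O1 as the C2 alkoxide, and the product rests as the stabilised enolate of the 2-methoxy-1,3-dione 14, which makes the acyl transfer irreversible. On acidification the C2 hydroxyl re-adds to C7a (5-exo-trig, ring A re-closed) and loses water to the vinylogous ester, and the β-hydroxy ketone loses water through its C5 enol to give C4=C5. The closest known reaction types are the ketone-enolate aldol addition, intramolecular Claisen acylation of a ketone enolate by a lactone to a cyclic 1,3-dione, and acid-catalysed enol-ether formation of a 1,3-dione with a tethered alcohol. No stereocentre is created: the carbinol and methine centres at C4, C5 and C7 are erased, and C2, C3 and C3a carry no acidic hydrogen and are untouched. The selectivities needed are secured by the substrate: the aldehyde is far more electrophilic than the lactone, ketone 11 is symmetric, and only attack from C7 gives a six-membered ring, attack from C5 requiring a four-membered one. The alkoxide–enolate dianion also resists retro-aldol cleavage because that would release a ketone α,α'-dianion. The acid stage is kept catalytic and at 40 °C so that the C3a allyl group of the dienone does not migrate.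

Step 7
Reactants: 15 (2R,3S,3aS)-3a-allyl-5,7-dimethoxy-2-methyl-3-(3,4,5-trimethoxyphenyl)-3,3a-dihydrobenzofuran-6(2H)-one
Product: 16 (2R,3S,3aR,5S)-3a-allyl-5,7-dimethoxy-2-methyl-3-(3,4,5-trimethoxyphenyl)-3,3a,4,5-tetrahydrobenzofuran-6(2H)-one
Conditions: LiBH(s-Bu)3 (1.1 equiv), THF, −78 °C; t-BuCO2H (3 equiv) in THF, −78 °C; pH 7 buffer, no oxidative work-up
Reagents that add atoms: none
Why: Conjugate hydride reduction with a trialkylborohydride: C6 is flanked by two methoxy-substituted sp2 carbons and C7a is a fully substituted, oxygen-deactivated β-carbon, so the bulky hydride should add at C4, the only open position of the cross-conjugated dienone; the C5=C6 enolate is then protonated at −78 °C by a hindered acid on the face opposite the pseudo-axial angular allyl group, which places the C5 methoxy group cis to allyl (5S). The neutral, non-oxidative work-up should avoid epimerisation of the α-methoxy ketone and leaves the terminal alkene untouched.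

## Compound list

1 | (R)-but-3-yn-2-ol | C[C@@H](O)C#C | starting material
2 | (R)-4-hydroxypent-2-ynoic acid | C[C@@H](O)C#CC(=O)O | intermediate
3 | (R,Z)-4-hydroxypent-2-enoic acid | C[C@@H](O)/C=C\C(=O)O | intermediate
4 | (R)-5-methylfuran-2(5H)-one | C[C@H]1OC(=O)C=C1 | intermediate
5 | 5-bromo-1,2,3-trimethoxybenzene | COc1cc(Br)cc(OC)c1OC | starting material
6 | (3,4,5-trimethoxyphenyl)magnesium bromide | COc1cc([Mg]Br)cc(OC)c1OC | intermediate
7 | trimethyl{[(4R,5R)-5-methyl-4-(3,4,5-trimethoxyphenyl)-4,5-dihydrofuran-2-yl]oxy}silane | C1=C(O[Si](C)(C)C)O[C@H](C)[C@H]1c2cc(OC)c(OC)c(OC)c2 | intermediate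
8 | (4R,5R)-5-methyl-4-(3,4,5-trimethoxyphenyl)dihydrofuran-2(3H)-one (aryl trans to methyl) | C1C(=O)O[C@H](C)[C@H]1c2cc(OC)c(OC)c(OC)c2 | intermediate
9 | (4S,5R)-3-(hydroxymethylidene)-5-methyl-4-(3,4,5-trimethoxyphenyl)dihydrofuran-2(3H)-one (Z enol drawn) | O/C=C1\C(=O)O[C@H](C)[C@H]1c2cc(OC)c(OC)c(OC)c2 | intermediate
10 | (3S,4S,5R)-3-allyl-5-methyl-2-oxo-4-(3,4,5-trimethoxyphenyl)tetrahydrofuran-3-carbaldehyde (allyl trans to aryl, aryl trans to methyl) | C=CC[C@]1(C=O)C(=O)O[C@H](C)[C@H]1c2cc(OC)c(OC)c(OC)c2 | intermediate
11 | 1,3-dimethoxyacetone (1,3-dimethoxypropan-2-one) | COCC(=O)COC | starting material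
12 | lithium (Z)-1,3-dimethoxyprop-1-en-2-olate | [Li+].CO/C=C(\[O-])COC | intermediate
13 | (3S,4S,5R)-3-allyl-3-(1-hydroxy-2,4-dimethoxy-3-oxobutyl)-5-methyl-4-(3,4,5-trimethoxyphenyl)dihydrofuran-2(3H)-one (side-chain epimers) | C=CC[C@]1(C(O)C(OC)C(=O)COC)C(=O)O[C@H](C)[C@H]1c2cc(OC)c(OC)c(OC)c2 | intermediate
14 | (4S)-4-allyl-5-hydroxy-4-[(1S,2R)-2-hydroxy-1-(3,4,5-trimethoxyphenyl)propyl]-2,6-dimethoxycyclohexane-1,3-dione (epimers at C2, C5, C6 of the dione ring) | C=CC[C@@]1(C(O)C(OC)C(=O)C(OC)C1=O)[C@H](c2cc(OC)c(OC)c(OC)c2)[C@@H](C)O | intermediate
15 | (2R,3S,3aS)-3a-allyl-5,7-dimethoxy-2-methyl-3-(3,4,5-trimethoxyphenyl)-3,3a-dihydrobenzofuran-6(2H)-one | C=CC[C@]12C=C(OC)C(=O)C(OC)=C1O[C@H](C)[C@H]2c3cc(OC)c(OC)c(OC)c3 | intermediate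
16 | (2R,3S,3aR,5S)-3a-allyl-5,7-dimethoxy-2-methyl-3-(3,4,5-trimethoxyphenyl)-3,3a,4,5-tetrahydrobenzofuran-6(2H)-one | C=CC[C@]12C[C@H](OC)C(=O)C(OC)=C1O[C@H](C)[C@H]2c3cc(OC)c(OC)c(OC)c3 | target

## Step count and risks

Total: 7 steps. Longest linear sequence: 7 steps (1 → 16); 5 enters in step 3 and 11 in step 6.

**Step 6 (key step).**
- What may go wrong: loss of the aldol adduct before ring B closes, either by reversal of the addition or by base-induced deformylation, because the aldehyde is neopentyl and cis to the aryl group. In the acid stage, acid-promoted migration of the C3a allyl group could accompany the dehydration.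
- Fallback (from 10 and 11, back at 15): 11 is silylated with Me3SiCl/Et3N/NaI to its enol ether {[(Z)-1,3-dimethoxyprop-1-en-2-yl]oxy}trimethylsilane F1. F1 adds to 10 in a Mukaiyama aldol reaction mediated by MgBr2·OEt2, so that no basic species meets the aldehyde, and aldol 13 is isolated. It is capped with Et3SiOSO2CF3/2,6-lutidine as (3S,4S,5R)-3-allyl-3-[2,4-dimethoxy-3-oxo-1-(triethylsilyloxy)butyl]-5-methyl-4-(3,4,5-trimethoxyphenyl)dihydrofuran-2(3H)-one F2. LiN(i-Pr)2 then performs the same Claisen closure to the silyloxy dione (4S)-4-allyl-4-[(1S,2R)-2-hydroxy-1-(3,4,5-trimethoxyphenyl)propyl]-2,6-dimethoxy-5-(triethylsilyloxy)cyclohexane-1,3-dione F3. Pyridinium p-toluenesulfonate closes ring A to (2R,3S,3aS)-3a-allyl-5,7-dimethoxy-2-methyl-4-(triethylsilyloxy)-3-(3,4,5-trimethoxyphenyl)-3,3a,4,5-tetrahydrobenzofuran-6(2H)-one F4. DBU removes the silanol by E1cB elimination to give 15 without strong acid or heat.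

**Step 7.**
- What may go wrong: competing 1,2-hydride addition at C6 or slow delivery to C4, which is next to a quaternary carbon; incomplete facial selectivity in the protonation of the C5 enolate; epimerisation of the α-methoxy ketone during work-up.
- Fallback (from 15, back at 16): copper hydride conjugate reduction with [(Ph3P)CuH]6 in the presence of t-BuMe2SiCl traps the enolate as tert-butyl{[(2R,3S,3aR)-3a-allyl-5,7-dimethoxy-2-methyl-3-(3,4,5-trimethoxyphenyl)-2,3,3a,4-tetrahydrobenzofuran-6-yl]oxy}dimethylsilane F5, which can be purified. Bu4NF with t-BuCO2H at −78 °C then releases and protonates the enolate in a separate step whose proton source can be varied, giving 16.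

**Step 5.**
- What may go wrong: persistent O-allylation, nucleophilic deformylation of the quaternary aldehyde once formed, or insufficient facial discrimination by the C3 aryl group.
- Fallback (from 9, back at 10): O-allylation with allyl bromide/K2CO3 in acetone gives (4S,5R)-3-[(allyloxy)methylidene]-5-methyl-4-(3,4,5-trimethoxyphenyl)dihydrofuran-2(3H)-one F6. Its thermal Claisen rearrangement (PhMe, 110 °C) transfers the allyl group to C3a through a chair transition state on the face away from the aryl group and gives 10 under neutral conditions.

**Step 3.**
- What may go wrong: incomplete anti selectivity because the directing methyl group is small, or partial racemisation of 4 through γ-deprotonation by the basic Grignard reagent.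
- Fallback (from 4, back at 8): rhodium-catalysed Hayashi–Miyaura addition of purchased (3,4,5-trimethoxyphenyl)boronic acid with [Rh(cod)OH]2 and the BINAP enantiomer whose facial preference matches attack anti to the methyl group. Reagent control then reinforces substrate control under nearly neutral conditions. This detour passes through no new compound (F0).

## Further compounds

F1 | step 6 | {[(Z)-1,3-dimethoxyprop-1-en-2-yl]oxy}trimethylsilane | CO/C=C(\O[Si](C)(C)C)COC
F2 | step 6 | (3S,4S,5R)-3-allyl-3-[2,4-dimethoxy-3-oxo-1-(triethylsilyloxy)butyl]-5-methyl-4-(3,4,5-trimethoxyphenyl)dihydrofuran-2(3H)-one | C=CC[C@]1(C(O[Si](CC)(CC)CC)C(OC)C(=O)COC)C(=O)O[C@H](C)[C@H]1c2cc(OC)c(OC)c(OC)c2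
F3 | step 6 | (4S)-4-allyl-4-[(1S,2R)-2-hydroxy-1-(3,4,5-trimethoxyphenyl)propyl]-2,6-dimethoxy-5-(triethylsilyloxy)cyclohexane-1,3-dione | C=CC[C@@]1(C(O[Si](CC)(CC)CC)C(OC)C(=O)C(OC)C1=O)[C@H](c2cc(OC)c(OC)c(OC)c2)[C@@H](C)O
F4 | step 6 | (2R,3S,3aS)-3a-allyl-5,7-dimethoxy-2-methyl-4-(triethylsilyloxy)-3-(3,4,5-trimethoxyphenyl)-3,3a,4,5-tetrahydrobenzofuran-6(2H)-one | C=CC[C@]12C(O[Si](CC)(CC)CC)C(OC)C(=O)C(OC)=C1O[C@H](C)[C@H]2c3cc(OC)c(OC)c(OC)c3
F5 | step 7 | tert-butyl{[(2R,3S,3aR)-3a-allyl-5,7-dimethoxy-2-methyl-3-(3,4,5-trimethoxyphenyl)-2,3,3a,4-tetrahydrobenzofuran-6-yl]oxy}dimethylsilane | C=CC[C@]12CC(OC)=C(O[Si](C)(C)C(C)(C)C)C(OC)=C1O[C@H](C)[C@H]2c3cc(OC)c(OC)c(OC)c3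
F6 | step 5 | (4S,5R)-3-[(allyloxy)methylidene]-5-methyl-4-(3,4,5-trimethoxyphenyl)dihydrofuran-2(3H)-one (E drawn) | C=CCO/C=C1/C(=O)O[C@H](C)[C@H]1c2cc(OC)c(OC)c(OC)c2
F0 | step 3 | none | none
A1 | alternative 1 | 3-(benzyloxy)-2,4-dimethoxy-6-[(3,4,5-trimethoxyphenyl)methylidene]cyclohexa-2,4-dien-1-one | O=C1C(OC)=C(OCc2ccccc2)C(OC)=CC1=Cc3cc(OC)c(OC)c(OC)c3
A2 | alternative 1 | tert-butyl (2S,3S)-6-(benzyloxy)-5,7-dimethoxy-3-(3,4,5-trimethoxyphenyl)-2,3-dihydrobenzofuran-2-carboxylate (trans) | c12cc(OC)c(OCc3ccccc3)c(OC)c1O[C@H](C(=O)OC(C)(C)C)[C@H]2c1cc(OC)c(OC)c(OC)c1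
A3 | alternative 2 | methyl 2-methoxy-3-[(5R)-5-methyl-2-oxo-2,5-dihydrofuran-3-yl]propanoate | C[C@H]1OC(=O)C(CC(OC)C(=O)OC)=C1
A4 | alternative 2 | methyl (2S)-3-[(3R,4S,5R)-3-allyl-5-methyl-2-oxo-4-(3,4,5-trimethoxyphenyl)tetrahydrofuran-3-yl]-2-methoxypropanoate | C=CC[C@]1(C[C@H](OC)C(=O)OC)C(=O)O[C@H](C)[C@H]1c1cc(OC)c(OC)c(OC)c1
A5 | alternative 3 | methyl (Z)-2-(bromomethyl)-3-(3,4,5-trimethoxyphenyl)prop-2-enoate | COC(=O)/C(CBr)=C/c1cc(OC)c(OC)c(OC)c1
A6 | alternative 3 | acetaldehyde | CC=O
A7 | alternative 3 | (4S,5R)-5-methyl-3-methylidene-4-(3,4,5-trimethoxyphenyl)dihydrofuran-2(3H)-one (trans) | C=C1C(=O)O[C@H](C)[C@H]1c1cc(OC)c(OC)c(OC)c1
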